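The coupling partner is the reagent I count. Alpha at 120 min has lost 25.1 % of its starting material and holds 23.5 % of target, close to one for one, and I assume one partner per target.

| flask | starting material | coupling partner | transfer agent | initiator | remark | time |
|---|---|---|---|---|---|---|
| zeta | 0.023 M | 0.0055 M (fed, over 3.0 h) | 2.3 mM | 1.1 mM | run made earlier; the fed solution adds 0.25 times the starting volume |  |
| epsilon | 0.023 M | 0.021 M (fed, over 3.0 h) | 2.3 mM | 1.1 mM | run made earlier; the fed solution adds 0.25 times the starting volume |  |
| alpha | 0.023 M | 0.0242 M (fed, over 3.0 h) | 1.6 mM | 1.1 mM | run made earlier; the fed solution adds 0.25 times the starting volume |  |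
| dusk | 0.023 M | 0.0242 M (fed, over 3.0 h) | 2.30 mM | 1.1 mM | the fed solution adds 0.25 times the starting volume | 4.0 h |
| summer | 0.023 M | 0.00800 M | 0.600 mM | 1.1 mM | everything together at the start, the whole solution of coupling partner included, so that from the start the volume is larger by 0.25 times the starting volume | 4.0 h |

- zeta (time / min: target / %, starting material / %): 10.0: 0, 100.7; 15.0: 0, 99.5; 20.0: 0.1, 99.6; 30.0: 0, 99.4; 50.0: 0.5, 99.5; 80.0: 2.4, 97.6; 120: 4.1, 93.8
- epsilon (time / min: target / %, starting material / %): 15.0: 0, 99.4; 30.0: 1.0, 98.4; 50.0: 3.6, 96.4; 60.0: 4.9, 94.7; 80.0: 7.8, 90.7; 90.0: 11.1, 89.9; 120: 16.7, 82.2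
- alpha (time / min: target / %, starting material / %): 25.0: 1.8, 97.6; 50.0: 5.0, 94.3; 80.0: 12.6, 87.3; 90.0: 15.2, 83.5; 120: 23.5, 74.9

(each reading ± 0.5 percentage points)

* which one finishes higher in amount of target, in percent of the starting material charged ("neither" within 2 percentage points) (dusk / summer / neither)
* amount of target at the end, in percent of the starting material charged, dusk
* amount of target at the end, in percent of the starting material charged, summer

- amounts are per litre of the starting volume; all of the dose is in the solution fed
- the earlier runs were read with a standard deviation of 0.5 percentage points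

So I fold the charges into one number, the partner equivalents:

E = [coupling partner] charged / [starting material] at the start

For summer 0.348 is this ratio of partner charged to starting material charged, and dusk has 1.05. With one partner and one starting material per target, E below one is the ceiling on target, which makes the partner the limiting reagent in summer.

E puts dusk above summer, but is it enough? No. By 120 min, target over partner fed reads 0.274 in epsilon and 0.257 in zeta, at charges 3.82 times apart. I therefore read the partner's use as pseudo-first-order, with k including the lag. A steady feed then integrates, with x = kt, to: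

target / fed = 1 − (1 − e^(−x))/x ≈ (x/2)/(1 + x/3)

Epsilon gives 0.336 h⁻¹. Alpha, with 0.335, gives 0.431 h⁻¹, faster, but alpha differs from epsilon both in transfer agent and in partner charge.

Dusk, with epsilon's k: 57.8 %

Summer holds less transfer agent than alpha, and I take alpha's k as the nearest reading I have: 28.6 %

The forecast also picks dusk, but with other figures: 37 % for dusk (29 % to 47 %) and 20 % for summer (11 % to 29 %). In its words, “Partner supply caps it, so dusk wins.”

Dusk ends at 48.6 % and summer at 29.3 %, so dusk finishes higher, both above the forecast's figures.

    initiator → 2 initiating radical (k = 0.0310 h⁻¹)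
    starting material + second chain carrier → by-product + first chain carrier (k = 7.69 × 10⁶ M⁻¹ h⁻¹)
    crystals ⇌ by-product, rate k3*(cs3 - [by-product]) while solid is left; crystals form when [by-product] > cs3 (solubility = 4.90 mM, k = 6.07 h⁻¹)
    2 second chain carrier → ended chains (k = 1.20 × 10⁶ M⁻¹ s⁻¹)
    target → over-reaction product B (k = 1.44 × 10⁻⁴ h⁻¹)
    starting material + initiating radical → capped initiator + first chain carrier (k = 2.41 × 10⁵ M⁻¹ s⁻¹)
    2 idle radical → ended radicals (k = 6.00 × 10⁶ M⁻¹ s⁻¹)
    coupling partner + first chain carrier → target + second chain carrier (k = 28500 M⁻¹ s⁻¹)
    transfer agent + first chain carrier → side product + idle radical (kL = 8.31 × 10⁶ M⁻¹ h⁻¹)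
    target → over-reaction product A (k = 0.0531 h⁻¹)

Summer keeps 0.18 % of its partner charge, and its target and over-reaction product A together come to 34.7 %, against E of 0.348. The neighbour of dusk with 0.0060 M of partner has E of 0.261. With 43 % of its charge left, that gives 15.0 %, and this neighbour holds 13.8 % of target and 1.19 % of over-reaction product A.

The numbers in the tables are calculated on assumed constants, and the scatter is random.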